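**Retrosynthetic overview** (labdane numbering is used for locants only)

1. Endgame: the C-17 aldehyde comes from selective oxidation of a primary alcohol, and the C-8 carbinol from equatorial addition of a hydroxymethyl anion equivalent to a 17-nor C-8 ketone.
2. Key disconnection: C-8 ketone ⇒ C-8=C-9 silyl enol ether ⇒ intramolecular Diels–Alder reaction of an acyclic triene (diene C-7=C-8(OSi)–C-9=C-10, dienophile C-5=C-6 carrying a removable nitro group, tether C-1 to C-4).
3. Enabling feature: ring B (C-5 to C-10) carries its only oxygen at C-8, so it is the cyclohexanone of a 2-silyloxydiene cycloadduct; the C-5–C-10 bond is shared by rings A and B, and C-4 is quaternary (no γ-hydrogen beside the nitroalkene), so one cycloaddition closes both rings.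
4. The triene is built linearly from a butynyl silyl ether, oxetane, 1,1-dimethylallene (asymmetric tert-prenylation sets C-3, the only stereocentre carried into the key step), a methyl/acetyl pair (carbomagnesiation fixes the C-9=C-10 geometry) and a (Z)-β-iodoenoate (side chain).
5. Ring order: rings A and B form together in step 11 (ring B as the cycloadduct ring, ring A through the tether); no ring is made before or after.

Key step: step 11

Assumption: in step 2 the (R)-SEGPHOS ligand is taken to give the (R)-carbinol; if Mosher ester analysis of the step 2 product shows the opposite sense, the enantiomeric ligand is used. Ring compounds are named with labdane locants; their configuration is given by CIP descriptors and by the SMILES.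

**Step 1**
Reactants: 1 tert-butyl(but-3-yn-1-yloxy)dimethylsilane; 2 oxetane
Product: 4 7-[(tert-butyldimethylsilyl)oxy]hept-4-yn-1-ol, via lithium acetylide 3 (not isolated)
Conditions: n-BuLi, THF, −78 °C; then BF3·OEt2, 2, −78 °C; aq NH4Cl
Reagents that add atoms: none
Why: BF3-promoted ring opening of oxetane by a lithium acetylide (alkynylation of a cyclic ether) should give the three-carbon-extended primary alcohol without forming a stereocentre.

**Step 2**
Reactants: 4 7-[(tert-butyldimethylsilyl)oxy]hept-4-yn-1-ol; 5 3-methylbuta-1,2-diene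
Product: 6 (4R)-10-[(tert-butyldimethylsilyl)oxy]-3,3-dimethyldec-1-en-7-yn-4-ol
Conditions: Ir(allyl)[(R)-SEGPHOS](4-cyano-3-nitrobenzoate-C,O) (5 mol %), toluene, 60 °C
Reagents that add atoms: none
Why: Iridium-catalysed transfer-hydrogenative carbonyl tert-prenylation from the alcohol oxidation level: the alcohol is dehydrogenated in situ and the aldehyde is attacked by the chiral (1,1-dimethylallyl)iridium species at its substituted terminus through a closed chair transition state, so the ligand should set C-3 as (R) while the quaternary C-4 and its vinyl group are made in the same event.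

**Step 3**
Reactants: 6 (4R)-10-[(tert-butyldimethylsilyl)oxy]-3,3-dimethyldec-1-en-7-yn-4-ol
Product: 7 (4R)-4,10-bis[(tert-butyldimethylsilyl)oxy]-3,3-dimethyldec-1-en-7-yne
Conditions: TBSOTf, 2,6-lutidine, CH2Cl2, −78 → 0 °C
Reagents that add atoms: tert-butyldimethylsilyl trifluoromethanesulfonate, CC(C)(C)[Si](C)(C)OS(=O)(=O)C(F)(F)F
Why: Silylation with the silyl triflate should protect the hindered neopentylic secondary alcohol, so that only one alkoxide can direct step 5.

**Step 4**
Reactants: 7 (4R)-4,10-bis[(tert-butyldimethylsilyl)oxy]-3,3-dimethyldec-1-en-7-yne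
Product: 8 (7R)-7-[(tert-butyldimethylsilyl)oxy]-8,8-dimethyldec-9-en-3-yn-1-ol
Conditions: CSA (10 mol %), MeOH–CH2Cl2 (1:1), 0 °C
Reagents that add atoms: none
Why: Acid-catalysed methanolysis (chemoselective desilylation) should cleave the unhindered primary silyl ether much faster than the secondary neopentylic one.

**Step 5**
Reactants: 8 (7R)-7-[(tert-butyldimethylsilyl)oxy]-8,8-dimethyldec-9-en-3-yn-1-ol
Product: 10 (3E,7R)-7-[(tert-butyldimethylsilyl)oxy]-3-(2-hydroxyethyl)-4,8,8-trimethyldeca-3,9-dien-2-one, via alkenylmagnesium bromide 9 (not isolated)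
Conditions: MeMgBr (5 equiv), Fe(acac)3 (20 mol %), THF, −20 → 0 °C; then MeC(O)N(OMe)Me (6 equiv), 0 °C → rt; aq NH4Cl
Reagents that add atoms: methylmagnesium bromide, C[Mg]Br; N-methoxy-N-methylacetamide, CC(=O)N(C)OC
Why: Iron-catalysed alkoxide-directed syn-carbomagnesiation of a homopropargylic alcohol delivers methyl to the alkyne carbon remote from the alkoxide (future C-10) and magnesium to the near one (future C-9), and acylation of this alkenylmagnesium by the Weinreb amide with retention should place the acetyl group cis to the new methyl group, fixing the (3E) geometry of the tetrasubstituted enone.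

**Step 6**
Reactants: 10 (3E,7R)-7-[(tert-butyldimethylsilyl)oxy]-3-(2-hydroxyethyl)-4,8,8-trimethyldeca-3,9-dien-2-one
Product: 11 (3E,7R)-7-[(tert-butyldimethylsilyl)oxy]-3-(2-iodoethyl)-4,8,8-trimethyldeca-3,9-dien-2-one
Conditions: I2, PPh3, imidazole, CH2Cl2, 0 °C → rt
Reagents that add atoms: iodine, II
Why: The Appel reaction should convert the primary alcohol into the iodide, leaving the enone, the silyl ether and the vinyl group untouched.

**Step 7**
Reactants: 12 methyl but-2-ynoate
Product: 13 methyl (2Z)-3-iodobut-2-enoate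
Conditions: NaI, AcOH, 115 °C
Reagents that add atoms: sodium iodide, [Na+].[I-]
Why: Conjugate hydroiodination of a 2-alkynoate (iodide adds to the β-carbon, protonation anti) should give the (Z)-β-iodoenoate, with iodine cis to the ester.

**Step 8**
Reactants: 11 (3E,7R)-7-[(tert-butyldimethylsilyl)oxy]-3-(2-iodoethyl)-4,8,8-trimethyldeca-3,9-dien-2-one; 13 methyl (2Z)-3-iodobut-2-enoate
Product: 15 methyl (2Z,6E,10R)-6-acetyl-10-[(tert-butyldimethylsilyl)oxy]-3,7,11,11-tetramethyltrideca-2,6,12-trienoate, via alkylzinc iodide 14 (not isolated)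
Conditions: Zn, LiCl, THF, 40 °C; then 13, PdCl2(DPEphos) (3 mol %), THF, rt
Reagents that add atoms: none
Why: LiCl-promoted zinc insertion into the primary iodide tolerates the ketone, and Negishi sp3–sp2 cross-coupling with the β-iodoenoate proceeds with retention of alkene geometry, so the (2Z)-enoate of the side chain should be formed directly.

**Step 9**
Reactants: 15 methyl (2Z,6E,10R)-6-acetyl-10-[(tert-butyldimethylsilyl)oxy]-3,7,11,11-tetramethyltrideca-2,6,12-trienoate
Product: 16 methyl (2Z,6E,10R,12E)-6-acetyl-10-[(tert-butyldimethylsilyl)oxy]-3,7,11,11-tetramethyl-13-nitrotrideca-2,6,12-trienoate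
Conditions: AgNO2 (3 equiv), TEMPO (0.4 equiv), 4 Å MS, ClCH2CH2Cl, 70 °C
Reagents that add atoms: silver nitrite, [Ag+].[O-]N=O
Why: Radical nitration of a terminal alkene (nitro radical addition to the unsubstituted terminus, then TEMPO-mediated dehydrogenation) should give the (E)-nitroalkene, because the electron-poor tri- and tetrasubstituted alkenes react far more slowly and the quaternary C-4 excludes isomerisation to an allylic nitro compound.

**Step 10**
Reactants: 16 methyl (2Z,6E,10R,12E)-6-acetyl-10-[(tert-butyldimethylsilyl)oxy]-3,7,11,11-tetramethyl-13-nitrotrideca-2,6,12-trienoate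
Product: 17 methyl (2Z,6E,10R,12E)-10-[(tert-butyldimethylsilyl)oxy]-6-{1-[(tert-butyldimethylsilyl)oxy]ethenyl}-3,7,11,11-tetramethyl-13-nitrotrideca-2,6,12-trienoate
Conditions: TBSOTf (1.3 equiv), i-Pr2NEt (2 equiv), CH2Cl2, −78 → −20 °C
Reagents that add atoms: tert-butyldimethylsilyl trifluoromethanesulfonate, CC(C)(C)[Si](C)(C)OS(=O)(=O)C(F)(F)F
Why: Soft enolisation of the methyl ketone (silyl triflate and hindered amine) should occur kinetically at the α′-methyl group and give the cross-conjugated 2-silyloxy diene without touching the ester or the nitroalkene.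

**Step 11**
Reactants: 17 methyl (2Z,6E,10R,12E)-10-[(tert-butyldimethylsilyl)oxy]-6-{1-[(tert-butyldimethylsilyl)oxy]ethenyl}-3,7,11,11-tetramethyl-13-nitrotrideca-2,6,12-trienoate
Product: 18 methyl (13Z)-(3R,5S,6R,10R)-3,8-bis[(tert-butyldimethylsilyl)oxy]-6-nitro-17-norlabda-8,13-dien-15-oate (trans-fused; nitro equatorial)
Conditions: toluene (0.005 M), BHT (10 mol %), 110 °C, sealed tube
Reagents that add atoms: none
Why: The step is a thermal, concerted but asynchronous normal-electron-demand [4+2] cycloaddition between the 2-silyloxy diene C-7=C-8–C-9=C-10 and the (E)-nitroalkene C-5=C-6; the closest known reaction types are the intramolecular Diels–Alder reaction of terminally nitro-activated 1,7,9-decatrienes to trans-decalins and cycloadditions of 4,4-disubstituted 2-silyloxydienes that create angular methyl groups. Ring B is the cyclohexene made by the cycloaddition itself (both new bonds, C-6–C-7 and C-5–C-10, lie in it), and ring A is closed in the same event by the four-atom tether C-1 to C-4 through the C-5–C-10 bond, a fused bicyclo[4.4.0] closure with the tether on the outside position of the diene terminus. At C-10 the (6E) geometry of the tetrasubstituted alkene puts the methyl group inside and the tether outside, so the methyl becomes angular; at C-5 the nitro-endo, tether-anti transition state places the hydrogen anti to that methyl (trans fusion); the absolute sense comes from C-3, whose silyloxy group sits equatorial in the chair-like tether so that the C-10 methyl ends cis to O-3. C-6 follows from suprafacial addition to the (E)-nitroalkene and is erased in step 12. The step needs endo over exo closure and one π-face over the other, which the endo preference of the nitro group, the bulky equatorial silyl ether beside the gem-dimethyl carbon and high dilution (against bimolecular Michael pathways) should secure.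

**Step 12**
Reactants: 18 methyl (13Z)-(3R,5S,6R,10R)-3,8-bis[(tert-butyldimethylsilyl)oxy]-6-nitro-17-norlabda-8,13-dien-15-oate
Product: 21 methyl (13Z)-(3R,5S,9S,10R)-3-hydroxy-8-oxo-17-norlabda-6,13-dien-15-oate, via silylated β-nitro ketone 19 (not isolated), via β-nitro ketone 20 (not isolated)
Conditions: HF (48 % aq), MeCN, 0 °C → rt; then Et3N (excess), 0 °C → rt
Reagents that add atoms: none
Why: Hydrolysis of the silyl enol ether protonates C-9 axially from the face opposite the angular methyl group (equatorial side chain, also the thermodynamic epimer), HF also removes the 3-O-silyl group, and Et3N should then cause E1cB loss of nitrous acid from the β-nitro ketone to give the conjugated enone.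

**Step 13**
Reactants: 21 methyl (13Z)-(3R,5S,9S,10R)-3-hydroxy-8-oxo-17-norlabda-6,13-dien-15-oate
Product: 22 methyl (13Z)-(3R,5S,9S,10R)-3-hydroxy-8-oxo-17-norlabd-13-en-15-oate
Conditions: [(Ph3P)CuH]6 (0.4 equiv), H2O (5 equiv), toluene, rt
Reagents that add atoms: none
Why: Copper hydride conjugate reduction should be chemoselective for the ring enone over the β,β-disubstituted enoate and touches no stereocentre.

**Step 14**
Reactants: 22 methyl (13Z)-(3R,5S,9S,10R)-3-hydroxy-8-oxo-17-norlabd-13-en-15-oate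
Product: 23 methyl (13Z)-(3R,5S,8R,9S,10R)-3,8-dihydroxy-17-[dimethyl(propan-2-yloxy)silyl]labd-13-en-15-oate
Conditions: i-PrO(Me)2SiCH2MgCl (4 equiv, separately prepared solution), THF, −40 → 0 °C; aq NH4Cl
Reagents that add atoms: [(isopropoxydimethylsilyl)methyl]magnesium chloride, CC(C)O[Si](C)(C)C[Mg]Cl
Why: Grignard addition of a hydroxymethyl anion equivalent to the ketone (faster than to the hindered conjugated ester at low temperature) should take the equatorial trajectory, because the axial face is blocked by the 1,3-diaxial C-10 methyl group, giving the axial C-8 hydroxyl (8R).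

**Step 15**
Reactants: 23 methyl (13Z)-(3R,5S,8R,9S,10R)-3,8-dihydroxy-17-[dimethyl(propan-2-yloxy)silyl]labd-13-en-15-oate
Product: 24 methyl (13Z)-(3R,5S,8R,9S,10R)-3,8,17-trihydroxylabd-13-en-15-oate
Conditions: H2O2 (30 % aq), KF, KHCO3, THF–MeOH (1:1), rt
Reagents that add atoms: hydrogen peroxide, OO
Why: Tamao–Fleming oxidation should replace the C–Si bond by C–OH under mildly basic fluoride/peroxide conditions that the electron-poor enoate tolerates.

**Step 16**
Reactants: 24 methyl (13Z)-(3R,5S,8R,9S,10R)-3,8,17-trihydroxylabd-13-en-15-oate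
Product: 25 methyl (13Z)-(3R,5S,8R,9S,10R)-3,8-dihydroxy-17-oxolabd-13-en-15-oate
Conditions: TEMPO (10 mol %), PhI(OAc)2 (1.1 equiv), CH2Cl2, rt
Reagents that add atoms: none
Why: Oxoammonium-mediated oxidation (TEMPO with a hypervalent iodine co-oxidant) should be selective for the primary alcohol over the hindered secondary C-3 and the tertiary C-8 alcohols, and stop at the aldehyde under anhydrous, near-neutral conditions that avoid α-ketol rearrangement.

**Compound list**

1 | tert-butyl(but-3-yn-1-yloxy)dimethylsilane | C#CCCO[Si](C)(C)C(C)(C)C | starting material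
2 | oxetane | C1COC1 | starting material
3 | {4-[(tert-butyldimethylsilyl)oxy]but-1-yn-1-yl}lithium | [Li]C#CCCO[Si](C)(C)C(C)(C)C | intermediate
4 | 7-[(tert-butyldimethylsilyl)oxy]hept-4-yn-1-ol | OCCCC#CCCO[Si](C)(C)C(C)(C)C | intermediate
5 | 3-methylbuta-1,2-diene | CC(C)=C=C | starting material
6 | (4R)-10-[(tert-butyldimethylsilyl)oxy]-3,3-dimethyldec-1-en-7-yn-4-ol | C=CC(C)(C)[C@H](O)CCC#CCCO[Si](C)(C)C(C)(C)C | intermediate
7 | (4R)-4,10-bis[(tert-butyldimethylsilyl)oxy]-3,3-dimethyldec-1-en-7-yne | C=CC(C)(C)[C@H](O[Si](C)(C)C(C)(C)C)CCC#CCCO[Si](C)(C)C(C)(C)C | intermediate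
8 | (7R)-7-[(tert-butyldimethylsilyl)oxy]-8,8-dimethyldec-9-en-3-yn-1-ol | C=CC(C)(C)[C@H](O[Si](C)(C)C(C)(C)C)CCC#CCCO | intermediate
9 | [(3E,7R)-1-(bromomagnesiooxy)-7-[(tert-butyldimethylsilyl)oxy]-4,8,8-trimethyldeca-3,9-dien-3-yl]magnesium bromide (methyl and magnesium cis) | C/C(CC[C@@H](O[Si](C)(C)C(C)(C)C)C(C)(C)C=C)=C(\[Mg]Br)CCO[Mg]Br | intermediate
10 | (3E,7R)-7-[(tert-butyldimethylsilyl)oxy]-3-(2-hydroxyethyl)-4,8,8-trimethyldeca-3,9-dien-2-one | CC(=O)/C(CCO)=C(\C)CC[C@@H](O[Si](C)(C)C(C)(C)C)C(C)(C)C=C | intermediate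
11 | (3E,7R)-7-[(tert-butyldimethylsilyl)oxy]-3-(2-iodoethyl)-4,8,8-trimethyldeca-3,9-dien-2-one | CC(=O)/C(CCI)=C(\C)CC[C@@H](O[Si](C)(C)C(C)(C)C)C(C)(C)C=C | intermediate
12 | methyl but-2-ynoate | CC#CC(=O)OC | starting material
13 | methyl (2Z)-3-iodobut-2-enoate | COC(=O)/C=C(/C)I | intermediate
14 | (3E,7R)-7-[(tert-butyldimethylsilyl)oxy]-3-[2-(iodozincio)ethyl]-4,8,8-trimethyldeca-3,9-dien-2-one | CC(=O)/C(CC[Zn]I)=C(\C)CC[C@@H](O[Si](C)(C)C(C)(C)C)C(C)(C)C=C | intermediate
15 | methyl (2Z,6E,10R)-6-acetyl-10-[(tert-butyldimethylsilyl)oxy]-3,7,11,11-tetramethyltrideca-2,6,12-trienoate | COC(=O)/C=C(/C)CC/C(C(C)=O)=C(/C)CC[C@@H](O[Si](C)(C)C(C)(C)C)C(C)(C)C=C | intermediate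
16 | methyl (2Z,6E,10R,12E)-6-acetyl-10-[(tert-butyldimethylsilyl)oxy]-3,7,11,11-tetramethyl-13-nitrotrideca-2,6,12-trienoate | COC(=O)/C=C(/C)CC/C(C(C)=O)=C(/C)CC[C@@H](O[Si](C)(C)C(C)(C)C)C(C)(C)/C=C/[N+](=O)[O-] | intermediate
17 | methyl (2Z,6E,10R,12E)-10-[(tert-butyldimethylsilyl)oxy]-6-{1-[(tert-butyldimethylsilyl)oxy]ethenyl}-3,7,11,11-tetramethyl-13-nitrotrideca-2,6,12-trienoate | COC(=O)/C=C(/C)CC/C(C(=C)O[Si](C)(C)C(C)(C)C)=C(/C)CC[C@@H](O[Si](C)(C)C(C)(C)C)C(C)(C)/C=C/[N+](=O)[O-] | intermediate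
18 | methyl (13Z)-(3R,5S,6R,10R)-3,8-bis[(tert-butyldimethylsilyl)oxy]-6-nitro-17-norlabda-8,13-dien-15-oate (trans-fused; H-5 anti to the C-10 methyl; 3-silyloxy equatorial and cis to the C-10 methyl; nitro equatorial) | COC(=O)/C=C(/C)CCC1=C(O[Si](C)(C)C(C)(C)C)C[C@@H]([N+](=O)[O-])[C@@H]2C(C)(C)[C@H](O[Si](C)(C)C(C)(C)C)CC[C@@]12C | intermediate
19 | methyl (13Z)-(3R,5S,6R,9S,10R)-3-[(tert-butyldimethylsilyl)oxy]-6-nitro-8-oxo-17-norlabd-13-en-15-oate | COC(=O)/C=C(/C)CC[C@H]1[C@]2(C)CC[C@@H](O[Si](C)(C)C(C)(C)C)C(C)(C)[C@H]2[C@H]([N+](=O)[O-])CC1=O | intermediate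
20 | methyl (13Z)-(3R,5S,6R,9S,10R)-3-hydroxy-6-nitro-8-oxo-17-norlabd-13-en-15-oate | COC(=O)/C=C(/C)CC[C@H]1[C@]2(C)CC[C@@H](O)C(C)(C)[C@H]2[C@H]([N+](=O)[O-])CC1=O | intermediate
21 | methyl (13Z)-(3R,5S,9S,10R)-3-hydroxy-8-oxo-17-norlabda-6,13-dien-15-oate | COC(=O)/C=C(/C)CC[C@H]1[C@]2(C)CC[C@@H](O)C(C)(C)[C@H]2C=CC1=O | intermediate
22 | methyl (13Z)-(3R,5S,9S,10R)-3-hydroxy-8-oxo-17-norlabd-13-en-15-oate (side chain equatorial) | COC(=O)/C=C(/C)CC[C@H]1[C@]2(C)CC[C@@H](O)C(C)(C)[C@H]2CCC1=O | intermediate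
23 | methyl (13Z)-(3R,5S,8R,9S,10R)-3,8-dihydroxy-17-[dimethyl(propan-2-yloxy)silyl]labd-13-en-15-oate (8-OH axial, cis to the C-10 methyl) | COC(=O)/C=C(/C)CC[C@H]1[C@]2(C)CC[C@@H](O)C(C)(C)[C@H]2CC[C@]1(O)C[Si](C)(C)OC(C)C | intermediate
24 | methyl (13Z)-(3R,5S,8R,9S,10R)-3,8,17-trihydroxylabd-13-en-15-oate | COC(=O)/C=C(/C)CC[C@H]1[C@]2(C)CC[C@@H](O)C(C)(C)[C@H]2CC[C@]1(O)CO | intermediate
25 | methyl (13Z)-(3R,5S,8R,9S,10R)-3,8-dihydroxy-17-oxolabd-13-en-15-oate, i.e. methyl (2Z)-5-[(1S,2R,4aS,6R,8aR)-2-formyl-2,6-dihydroxy-5,5,8a-trimethyldecahydronaphthalen-1-yl]-3-methylpent-2-enoate | COC(=O)/C=C(/C)CC[C@H]1[C@]2(C)CC[C@@H](O)C(C)(C)[C@H]2CC[C@]1(O)C=O | target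

**Step count and risks**

Total: 16 steps. Longest linear sequence: 15 steps (steps 1–6 and 8–16; step 7 prepares the coupling partner 13).

The three steps most likely to fail:

Step 11. The bond between the fully substituted diene terminus C-10 and C-5 (flanked by the quaternary C-4) must form in a crowded transition state. If the cycloaddition is too slow at 110 °C, bimolecular Michael-type oligomerisation of the nitroalkene or closure through the exo (cis-fused) transition state may take over. A minor cis-fused adduct alone would still be repairable, because C-5 becomes the epimerisable γ-position of enone 21; wrong π-facial selectivity would not be. The fallback is a Lewis-acid-catalysed cycloaddition of an enal followed by decarbonylation; it sets out from 15 and returns at 22. Cross-metathesis of the vinyl group of 15 with crotonaldehyde (second-generation Hoveyda–Grubbs catalyst, CH2Cl2, 40 °C) should give the (E)-enal F1. TBSOTf and i-Pr2NEt should convert it into the silyl dienol ether F2. Me2AlCl (CH2Cl2, −78 → −20 °C) should promote an endo-selective intramolecular Diels–Alder reaction to the trans-fused cycloadduct aldehyde F3. Tsuji–Wilkinson decarbonylation with RhCl(PPh3)3 (toluene, 110 °C) should remove the formyl carbon and give the bis-silyl compound F4. Aqueous HF in MeCN should then give, by way of the 3-O-silyl ketone F5, ketone 22, so that steps 12 and 13 are not needed.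

Step 9. Addition of the nitro radical to the neopentylic vinyl group may be slow, so that incomplete conversion or attack on the enone and enoate alkenes may result. The fallback replaces nitro by sulfonyl activation; it sets out from 15 and returns at 21. Iodosulfonylation with PhSO2Na and I2 (EtOAc–H2O, rt) and dehydroiodination with Et3N should give, via the β-iodo sulfone F6, the (E)-vinyl sulfone F7. TBSOTf and i-Pr2NEt should give the sulfonyl triene F8, and heating (xylene, 150 °C, BHT) should give the sulfone cycloadduct F9. Aqueous HF in MeCN should lead through the silylated β-sulfonyl ketone F10 to the β-sulfonyl hydroxy ketone F11, and DBU (E1cB loss of benzenesulfinate) should then give enone 21.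

Step 5. The chelated, tetrasubstituted alkenylmagnesium 9 may be acylated too slowly by the Weinreb amide, so that protonation on work-up dominates. The fallback uses iodination and cross-coupling in place of acylation; it sets out from 8 and returns at 10. The carbomagnesiation mixture containing 9 is quenched with I2 (THF, −78 °C → rt) to give the alkenyl iodide F12. Stille coupling with tributyl(1-ethoxyvinyl)stannane (Pd(PPh3)4, CuI, DMF, 50 °C) should give the 2-ethoxy diene F13, whose hydrolysis with oxalic acid in wet THF should give enone 10.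

**Further compounds**

F1 | step 11 | methyl (2Z,6E,10R,12E)-6-acetyl-10-[(tert-butyldimethylsilyl)oxy]-3,7,11,11-tetramethyl-14-oxotetradeca-2,6,12-trienoate | COC(=O)/C=C(/C)CC/C(C(C)=O)=C(/C)CC[C@@H](O[Si](C)(C)C(C)(C)C)C(C)(C)/C=C/C=O
F2 | step 11 | methyl (2Z,6E,10R,12E)-10-[(tert-butyldimethylsilyl)oxy]-6-{1-[(tert-butyldimethylsilyl)oxy]ethenyl}-3,7,11,11-tetramethyl-14-oxotetradeca-2,6,12-trienoate | COC(=O)/C=C(/C)CC/C(C(=C)O[Si](C)(C)C(C)(C)C)=C(/C)CC[C@@H](O[Si](C)(C)C(C)(C)C)C(C)(C)/C=C/C=O
F3 | step 11 | 6-formyl analogue of 18 (formyl equatorial, in place of nitro) | COC(=O)/C=C(/C)CCC1=C(O[Si](C)(C)C(C)(C)C)C[C@@H](C=O)[C@@H]2C(C)(C)[C@H](O[Si](C)(C)C(C)(C)C)CC[C@@]12C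
F4 | step 11 | methyl (13Z)-(3R,5S,10R)-3,8-bis[(tert-butyldimethylsilyl)oxy]-17-norlabda-8,13-dien-15-oate | COC(=O)/C=C(/C)CCC1=C(O[Si](C)(C)C(C)(C)C)CC[C@@H]2C(C)(C)[C@H](O[Si](C)(C)C(C)(C)C)CC[C@@]12C
F5 | step 11 | 3-O-(tert-butyldimethylsilyl) ether of 22 | COC(=O)/C=C(/C)CC[C@H]1[C@]2(C)CC[C@@H](O[Si](C)(C)C(C)(C)C)C(C)(C)[C@H]2CCC1=O
F6 | step 9 | methyl (2Z,6E,10R)-6-acetyl-10-[(tert-butyldimethylsilyl)oxy]-12-iodo-3,7,11,11-tetramethyl-13-(phenylsulfonyl)trideca-2,6-dienoate (both epimers at the iodine-bearing carbon) | COC(=O)/C=C(/C)CC/C(C(C)=O)=C(/C)CC[C@@H](O[Si](C)(C)C(C)(C)C)C(C)(C)C(I)CS(=O)(=O)c1ccccc1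
F7 | step 9 | methyl (2Z,6E,10R,12E)-6-acetyl-10-[(tert-butyldimethylsilyl)oxy]-3,7,11,11-tetramethyl-13-(phenylsulfonyl)trideca-2,6,12-trienoate | COC(=O)/C=C(/C)CC/C(C(C)=O)=C(/C)CC[C@@H](O[Si](C)(C)C(C)(C)C)C(C)(C)/C=C/S(=O)(=O)c1ccccc1
F8 | step 9 | 13-(phenylsulfonyl) analogue of 17 (sulfonyl in place of nitro) | COC(=O)/C=C(/C)CC/C(C(=C)O[Si](C)(C)C(C)(C)C)=C(/C)CC[C@@H](O[Si](C)(C)C(C)(C)C)C(C)(C)/C=C/S(=O)(=O)c1ccccc1
F9 | step 9 | 6-(phenylsulfonyl) analogue of 18 (sulfonyl equatorial, in place of nitro) | COC(=O)/C=C(/C)CCC1=C(O[Si](C)(C)C(C)(C)C)C[C@@H](S(=O)(=O)c2ccccc2)[C@@H]3C(C)(C)[C@H](O[Si](C)(C)C(C)(C)C)CC[C@@]13C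
F10 | step 9 | 6-(phenylsulfonyl) analogue of 19 | COC(=O)/C=C(/C)CC[C@H]1[C@]2(C)CC[C@@H](O[Si](C)(C)C(C)(C)C)C(C)(C)[C@H]2[C@H](S(=O)(=O)c3ccccc3)CC1=O
F11 | step 9 | 6-(phenylsulfonyl) analogue of 20 | COC(=O)/C=C(/C)CC[C@H]1[C@]2(C)CC[C@@H](O)C(C)(C)[C@H]2[C@H](S(=O)(=O)c3ccccc3)CC1=O
F12 | step 5 | (3E,7R)-7-[(tert-butyldimethylsilyl)oxy]-3-iodo-4,8,8-trimethyldeca-3,9-dien-1-ol (iodine cis to the C-4 methyl) | C/C(CC[C@@H](O[Si](C)(C)C(C)(C)C)C(C)(C)C=C)=C(\I)CCO
F13 | step 5 | (3E,7R)-7-[(tert-butyldimethylsilyl)oxy]-3-(1-ethoxyethenyl)-4,8,8-trimethyldeca-3,9-dien-1-ol | C=C(OCC)/C(CCO)=C(\C)CC[C@@H](O[Si](C)(C)C(C)(C)C)C(C)(C)C=C
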